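Numbering follows quinic acid. C1 bears OH and the carboxyl carbon C7, C2 and C6 are the CH2 groups, C3 bears the free OH, and C4 and C5 bear the vanillate esters.
Retrosynthesis: cut the ester bonds O4–C(O)Ar and O5–C(O)Ar. Return C4 to a symmetric dimethyl ketal and C1(OH)–C7O2H to an exocyclic C1=C7H2. Then cut the ring bonds C2–C3 and C6–C5 together, which leaves a propane-1,3-diol (C3–C4–C5) and a 2-methylidenepropane-1,3-diyl diester (C2–C1(=C7)–C6).
Enabling feature: the cyclohexane ring hides a twofold axis through C1 and C4. C3 and C5 are both R carbinol carbons, each tied to C1 by one CH2, so C2–C3 and C6–C5 are symmetry-equivalent. One chiral catalyst can forge both in a redox-neutral double carbonyl allylation ([3+3] annulation).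
Forward: the only ring arises in that step. C1=C7 is then dihydroxylated and C7 oxidised, O5 is acylated, C4 is unmasked and reduced, O4 is acylated, and all benzyl groups fall in one hydrogenolysis.
Stereochemistry: C3 and C5 come from the iridium catalyst, reinforced by the ring-closing transition state. C1 needs no facial control (homotopic alkene faces) and becomes defined when a boronate that can bridge only the cis pair O1/O3 leaves O5 alone to be acylated. C4 comes from axial hydride attack on a conformationally biased ketone.

Key step: step 3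

Assumption: the (R)-ligand is taken to open the Re face of the transient aldehydes, by analogy with simple primary alcohols; if the sense proves opposite, the equally available (S)-ligand is used and nothing else changes.

Step 1
Reactants: 1 1,3-dihydroxyacetone dimer (2,5-bis(hydroxymethyl)-1,4-dioxane-2,5-diol)
Product: 2 2,2-dimethoxypropane-1,3-diol
Conditions: HC(OMe)3, TsOH·H2O (cat.), MeOH, rt
Reagents that add atoms: trimethyl orthoformate, COC(OC)OC; methanol, CO
Why: Acid-catalysed ketalisation of the monomer released from the dimer, driven by the orthoester as water scavenger, masks C4 as a symmetric centre without α-hydrogen.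

Step 2
Reactants: 3 2-methylidenepropane-1,3-diol
Product: 4 2-methylidenepropane-1,3-diyl bis(tert-butyl carbonate)
Conditions: Boc2O (2.2 equiv), DMAP (10 mol %), CH2Cl2, 0 °C to rt
Reagents that add atoms: di-tert-butyl dicarbonate, CC(C)(C)OC(=O)OC(=O)OC(C)(C)C
Why: DMAP-catalysed O-acylation of the two primary allylic alcohols (carbonate formation) gives leaving groups that ionise readily and, unlike acetates, do not wander onto other alcohols.

Step 3
Reactants: 2 2,2-dimethoxypropane-1,3-diol; 4 2-methylidenepropane-1,3-diyl bis(tert-butyl carbonate)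
Product: 7 (1R,3R)-2,2-dimethoxy-5-methylidenecyclohexane-1,3-diol, via monoadduct carbonate 5 (not isolated), via hydroxy aldehyde 6 (not isolated)
Conditions: [Ir(cod)Cl]2 (5 mol %), (R)-Cl,MeO-BIPHEP (10 mol %), 4-chloro-3-nitrobenzoic acid (20 mol %), Cs2CO3 (40 mol %), THF (0.02 M), 80 °C (sealed), 4 (1.0 equiv) added by syringe pump
Reagents that add atoms: none
Why: Proposed new method: the π-allyl iridium C,O-benzoate formed in situ dehydrogenates one CH2OH of 2 to the non-enolisable α,α-dimethoxy aldehyde, the iridium hydride is deprotonated to monovalent iridium, this ionises one carbonate of 4, and the resulting nucleophilic σ-allyl complex of trivalent iridium adds through its γ-carbon in a closed chair to give 5 (bond C6–C5), after which alkoxide exchange to the remaining CH2OH, β-hydride elimination to 6 and ionisation of the second carbonate repeat the cycle inside one molecule and close bond C2–C3, so that in each event two natively electrophilic carbons (allylic C–O and carbonyl C) are joined by polarity reversal with the substrate's own hydrogen as reductant. The closest known reaction types are the iridium-catalysed two-directional double allylation of propane-1,3-diols, 2,2-disubstituted ones included, with allyl esters and the iridium-catalysed C-allylation of 1,3-diols with this same bis-carbonate, which stops after one C–C bond; new is that the second donor and the second carbinol sit in one molecule. The cyclohexane ring closes 6-exo-trig at the aldehyde carbon through a chair–chair, bicyclo[3.3.1]nonane-like transition state in which the forming carbocycle and the six-membered Ir–O=C3···C2=C1–C7 array share C3, C2 and C1. C5 is set by the ligand, which leaves the Re face of the aldehyde open; C3 is set by the same preference and, in the matched sense, by the transition state, where the iridium-bound O3 must be axial on the forming chair while the C5–O bond stays equatorial, which is the trans (3R,5R) diol. Material of the wrong configuration at C5 is led to the meso cis-diol, a separable diastereomer, so the enantiomeric purity of 7 should exceed that of a single addition. The step needs ring closure to outrun a second intermolecular allylation and O-allylation: slow addition of equimolar 4 at high dilution, the gem-dimethoxy group at C4 (gem-disubstituent effect, no α-hydrogen, hence no enolisation, elimination or epimerisation) and the 1,3-diol motif that hands the metal from O5 to the neighbouring CH2OH secure the first, the nucleophilic character of these allyl complexes the second, and the catalyst's preference for primary over secondary carbinols protects the product.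

Step 4
Reactants: 7 (1R,3R)-2,2-dimethoxy-5-methylidenecyclohexane-1,3-diol
Product: 8 (3R,5R)-1-(hydroxymethyl)-4,4-dimethoxycyclohexane-1,3,5-triol
Conditions: K2OsO4·2H2O (1 mol %), NMO, acetone–H2O 4:1, rt
Reagents that add atoms: N-methylmorpholine N-oxide, C[N+]1([O-])CCOCC1; water, O
Why: Catalytic osmium tetroxide syn-dihydroxylation of the 1,1-disubstituted alkene can give only one tetrol, because the twofold axis of 7 runs along C4···C1=C7 and makes the two alkene faces homotopic, so C1 needs no facial control.

Step 5
Reactants: 8 (3R,5R)-1-(hydroxymethyl)-4,4-dimethoxycyclohexane-1,3,5-triol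
Product: 10 benzyl (3R,5R)-1,3,5-trihydroxy-4,4-dimethoxycyclohexane-1-carboxylate, via hydroxy acid 9 (not isolated)
Conditions: TEMPO (10 mol %), NaOCl (5 mol %), NaClO2, MeCN/phosphate buffer pH 6.8, 35 °C; freeze-dry; then BnBr, NaHCO3, DMF, rt
Reagents that add atoms: sodium chlorite, [Na+].[O-]Cl=O; benzyl bromide, BrCc1ccccc1
Why: Nitroxyl-catalysed chlorite oxidation takes the primary alcohol of a 1,2-diol to the α-hydroxy acid without glycol cleavage and spares the hindered secondary carbinols, and SN2 O-alkylation of the crude carboxylate then gives the benzyl ester.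

Step 6
Reactants: 11 4-(benzyloxy)-3-methoxybenzoic acid
Product: 12 4-(benzyloxy)-3-methoxybenzoyl chloride
Conditions: (COCl)2, DMF (cat.), CH2Cl2, 0 °C to rt
Reagents that add atoms: oxalyl chloride, O=C(Cl)C(=O)Cl
Why: Acid chloride formation through catalytic chloroiminium (Vilsmeier-type) activation is routine for this benzyl-protected acid.

Step 7
Reactants: 10 benzyl (3R,5R)-1,3,5-trihydroxy-4,4-dimethoxycyclohexane-1-carboxylate; 12 4-(benzyloxy)-3-methoxybenzoyl chloride
Product: 15 benzyl (1S,3R,5R)-5-{[4-(benzyloxy)-3-methoxybenzoyl]oxy}-1,3-dihydroxy-4,4-dimethoxycyclohexane-1-carboxylate, via boronate 13 (not isolated), via acylated boronate 14 (not isolated)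
Conditions: PhB(OH)2 (1.05 equiv), 4 Å MS, CH2Cl2, rt; then 12 (1.3 equiv), pyridine, DMAP (cat.), 0 to 40 °C; then pinacol, rt
Reagents that add atoms: none
Why: Transient boronate protection works here because only O1 and O3 are cis-1,3-diaxial and can be spanned by the planar boron in a six-membered ring, so the DMAP-catalysed acylation can reach only O5, the hydroxyl cis to CO2Bn, which defines C1 as S, and transesterification to pinacol then frees O1 and O3.

Step 8
Reactants: 15 benzyl (1S,3R,5R)-5-{[4-(benzyloxy)-3-methoxybenzoyl]oxy}-1,3-dihydroxy-4,4-dimethoxycyclohexane-1-carboxylate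
Product: 16 benzyl (1S,3R,5R)-5-{[4-(benzyloxy)-3-methoxybenzoyl]oxy}-1,3-dihydroxy-4-oxocyclohexane-1-carboxylate
Conditions: 2 M aq. HCl–THF 1:1, 45 °C
Reagents that add atoms: water, O
Why: Acid-catalysed ketal hydrolysis frees the C4 ketone under warm dilute acid that secondary aryl esters and benzyl esters tolerate, and neither C2 nor C6 carries a leaving group that the new ketone could expel.

Step 9
Reactants: 16 benzyl (1S,3R,5R)-5-{[4-(benzyloxy)-3-methoxybenzoyl]oxy}-1,3-dihydroxy-4-oxocyclohexane-1-carboxylate
Product: 17 benzyl (1S,3R,4R,5R)-5-{[4-(benzyloxy)-3-methoxybenzoyl]oxy}-1,3,4-trihydroxycyclohexane-1-carboxylate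
Conditions: NaBH4, CeCl3·7H2O, MeOH–CH2Cl2, −78 °C
Reagents that add atoms: none
Why: In this Luche reduction the equatorial CO2Bn and O5 ester hold the chair that has O1 and O3 axial, so the small hydride attacks C4 axially and anti to the axial C3–O bond and gives the equatorial 4-OH, cis to O3 and trans to O5 (4R), while the low temperature disfavours acyl shift.

Step 10
Reactants: 17 benzyl (1S,3R,4R,5R)-5-{[4-(benzyloxy)-3-methoxybenzoyl]oxy}-1,3,4-trihydroxycyclohexane-1-carboxylate; 12 4-(benzyloxy)-3-methoxybenzoyl chloride
Product: 18 benzyl (1S,3R,4R,5R)-4,5-bis{[4-(benzyloxy)-3-methoxybenzoyl]oxy}-1,3-dihydroxycyclohexane-1-carboxylate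
Conditions: 12 (1.1 equiv), Ph2BOCH2CH2NH2 (10 mol %), iPr2NEt, MeCN, rt
Reagents that add atoms: none
Why: In borinic acid-catalysed site-selective acylation the catalyst binds the cis-3,4-diol as a tetracoordinate borinate and activates its equatorial oxygen O4, while axial O3 and tertiary O1 stay free.

Step 11
Reactants: 18 benzyl (1S,3R,4R,5R)-4,5-bis{[4-(benzyloxy)-3-methoxybenzoyl]oxy}-1,3-dihydroxycyclohexane-1-carboxylate
Product: 19 burkinabin C, (1S,3R,4R,5R)-1,3-dihydroxy-4,5-bis[(4-hydroxy-3-methoxybenzoyl)oxy]cyclohexane-1-carboxylic acid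
Conditions: H2 (1 atm), 10 % Pd/C, EtOAc–EtOH, rt
Reagents that add atoms: none
Why: Hydrogenolysis over palladium cleaves the two aryl benzyl ethers and the benzyl ester under neutral conditions that leave the aryl esters and all stereocentres untouched and give no opening for acyl migration.

Compound list
1 | 1,3-dihydroxyacetone dimer | OCC1(O)COC(O)(CO)CO1 | starting material
2 | 2,2-dimethoxypropane-1,3-diol | COC(CO)(CO)OC | intermediate
3 | 2-methylidenepropane-1,3-diol | C=C(CO)CO | starting material
4 | 2-methylidenepropane-1,3-diyl bis(tert-butyl carbonate) | C=C(COC(=O)OC(C)(C)C)COC(=O)OC(C)(C)C | intermediate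
5 | monoadduct carbonate, tert-butyl (4R)-4,6-dihydroxy-5,5-dimethoxy-2-methylidenehexyl carbonate (not isolated) | CC(C)(C)OC(=O)OCC(=C)C[C@@H](O)C(OC)(OC)CO | intermediate
6 | hydroxy aldehyde, tert-butyl (4R)-4-hydroxy-5,5-dimethoxy-2-methylidene-6-oxohexyl carbonate (not isolated) | CC(C)(C)OC(=O)OCC(=C)C[C@@H](O)C(OC)(OC)C=O | intermediate
7 | (1R,3R)-2,2-dimethoxy-5-methylidenecyclohexane-1,3-diol (trans-diol, C2-symmetric) | C=C1C[C@@H](O)C(OC)(OC)[C@H](O)C1 | intermediate
8 | (3R,5R)-1-(hydroxymethyl)-4,4-dimethoxycyclohexane-1,3,5-triol | OCC1(O)C[C@@H](O)C(OC)(OC)[C@H](O)C1 | intermediate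
9 | hydroxy acid, (3R,5R)-1,3,5-trihydroxy-4,4-dimethoxycyclohexane-1-carboxylic acid (not isolated) | OC(=O)C1(O)C[C@@H](O)C(OC)(OC)[C@H](O)C1 | intermediate
10 | benzyl (3R,5R)-1,3,5-trihydroxy-4,4-dimethoxycyclohexane-1-carboxylate | O=C(OCc1ccccc1)C2(O)C[C@@H](O)C(OC)(OC)[C@H](O)C2 | intermediate
11 | 4-(benzyloxy)-3-methoxybenzoic acid | COc1cc(C(=O)O)ccc1OCc1ccccc1 | starting material
12 | 4-(benzyloxy)-3-methoxybenzoyl chloride | COc1cc(C(=O)Cl)ccc1OCc1ccccc1 | intermediate
13 | boronate, O1,O3-phenylboronate of 10 (not isolated) | COC1(OC)[C@H]2C[C@@](OB(c3ccccc3)O2)(C(=O)OCc3ccccc3)C[C@H]1O | intermediate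
14 | acylated boronate, O1,O3-phenylboronate of 15 (not isolated) | COC1(OC)[C@H]2C[C@@](OB(c3ccccc3)O2)(C(=O)OCc3ccccc3)C[C@H]1OC(=O)c1ccc(OCc2ccccc2)c(OC)c1 | intermediate
15 | benzyl (1S,3R,5R)-5-{[4-(benzyloxy)-3-methoxybenzoyl]oxy}-1,3-dihydroxy-4,4-dimethoxycyclohexane-1-carboxylate (O5 ester cis to CO2Bn, O3 cis to O1) | COC1(OC)[C@H](O)C[C@@](O)(C(=O)OCc2ccccc2)C[C@H]1OC(=O)c1ccc(OCc2ccccc2)c(OC)c1 | intermediate
16 | benzyl (1S,3R,5R)-5-{[4-(benzyloxy)-3-methoxybenzoyl]oxy}-1,3-dihydroxy-4-oxocyclohexane-1-carboxylate | O=C1[C@H](O)C[C@@](O)(C(=O)OCc2ccccc2)C[C@H]1OC(=O)c1ccc(OCc2ccccc2)c(OC)c1 | intermediate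
17 | benzyl (1S,3R,4R,5R)-5-{[4-(benzyloxy)-3-methoxybenzoyl]oxy}-1,3,4-trihydroxycyclohexane-1-carboxylate | O[C@@H]1[C@H](O)C[C@@](O)(C(=O)OCc2ccccc2)C[C@H]1OC(=O)c1ccc(OCc2ccccc2)c(OC)c1 | intermediate
18 | benzyl (1S,3R,4R,5R)-4,5-bis{[4-(benzyloxy)-3-methoxybenzoyl]oxy}-1,3-dihydroxycyclohexane-1-carboxylate | COc1cc(C(=O)O[C@@H]2[C@H](O)C[C@@](O)(C(=O)OCc3ccccc3)C[C@H]2OC(=O)c2ccc(OCc3ccccc3)c(OC)c2)ccc1OCc1ccccc1 | intermediate
19 | burkinabin C (4,5-di-O-vanilloylquinic acid) | COc1cc(C(=O)O[C@@H]2[C@H](O)C[C@@](O)(C(=O)O)C[C@H]2OC(=O)c2ccc(O)c(OC)c2)ccc1O | target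

Total step count: 11. Longest linear sequence: 9 steps (1, 3, 4, 5, 7, 8, 9, 10, 11).

Steps most likely to fail

Step 3. Ring closure may lose out to intermolecular allylation (open-chain double adducts, oligomers), or the catalyst may fail to ionise the more hindered carbonate of the monoadduct. The fallback makes the two bonds one after the other by known reactions.
- It sets out from 2 and 4. The same iridium-catalysed C-allylation is run with an excess of 2 and stopped at monoadduct carbonate 5, which is isolated.
- TEMPO/PhI(OAc)2 in CH2Cl2 oxidises only its primary alcohol, giving hydroxy aldehyde 6.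
- Pd(PPh3)4/InI in THF converts the allylic carbonate into an allylindium species. This adds to the aldehyde through the same closed chair–chair arrangement (new oxygen axial, C5–O equatorial, hence trans), and the route is rejoined at 7.
- No compound outside the list arises (F0).

Step 8. The ketal is deactivated by two α-oxygen neighbours, so hydrolysis may be slow enough for loss of the aryl ester or of a benzyl group to compete. The fallback unmasks C4 before any aryl ester is present and then installs both esters at once.
- It sets out from 10. 2 M HCl–THF gives benzyl (3R,5R)-1,3,5-trihydroxy-4-oxocyclohexane-1-carboxylate F1.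
- PhB(OH)2 bridges O1 and O3 to give the boronate ketone F2.
- Me4NBH(OAc)3 in MeCN/AcOH binds to the free O5–H and delivers hydride to the face of C4 syn to O5. This should give the boronate 4,5-diol F3 (O4 trans to O5).
- Acid chloride 12 (2.5 equiv, pyridine, DMAP) acylates both hydroxyls to the boronate diester F4, and pinacol releases 18.

Step 10. Acylation may stray to O3, or the new ester may shift from O4 to the cis O3 under base. The fallback replaces catalyst-controlled site selection by a protecting group.
- It sets out from 15. O3 is capped under neutral conditions (2-benzyloxy-1-methylpyridinium triflate, MgO, PhCF3, 85 °C) to give the 3-O-benzyl ketal F5.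
- Hydrolysis as in step 8 gives the 3-O-benzyl ketone F6.
- Luche reduction gives the 3-O-benzyl 4-alcohol F7, in which O4–H is the only secondary hydroxyl.
- Plain DMAP-catalysed acylation by 12 gives the 3-O-benzyl diester F8. The hydrogenolysis of step 11 then removes four benzyl groups and comes back at 19.

Further compounds
F0 | step 3 | none | none
F1 | step 8 | benzyl (3R,5R)-1,3,5-trihydroxy-4-oxocyclohexane-1-carboxylate | O=C1[C@H](O)CC(O)(C(=O)OCc2ccccc2)C[C@H]1O
F2 | step 8 | boronate ketone, O1,O3-phenylboronate of F1 | O=C1[C@H]2C[C@@](OB(c3ccccc3)O2)(C(=O)OCc3ccccc3)C[C@H]1O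
F3 | step 8 | boronate 4,5-diol, O1,O3-phenylboronate of benzyl quinate | O[C@@H]1[C@H]2C[C@@](OB(c3ccccc3)O2)(C(=O)OCc3ccccc3)C[C@H]1O
F4 | step 8 | boronate diester, O1,O3-phenylboronate of 18 | COc1cc(C(=O)O[C@@H]2[C@H]3C[C@@](OB(c4ccccc4)O3)(C(=O)OCc4ccccc4)C[C@H]2OC(=O)c2ccc(OCc3ccccc3)c(OC)c2)ccc1OCc1ccccc1
F5 | step 10 | 3-O-benzyl ketal, 3-O-benzyl ether of 15 | COC1(OC)[C@H](OCc2ccccc2)C[C@@](O)(C(=O)OCc2ccccc2)C[C@H]1OC(=O)c1ccc(OCc2ccccc2)c(OC)c1
F6 | step 10 | 3-O-benzyl ketone, 3-O-benzyl ether of 16 | O=C1[C@H](OCc2ccccc2)C[C@@](O)(C(=O)OCc2ccccc2)C[C@H]1OC(=O)c1ccc(OCc2ccccc2)c(OC)c1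
F7 | step 10 | 3-O-benzyl 4-alcohol, 3-O-benzyl ether of 17 | O[C@@H]1[C@H](OCc2ccccc2)C[C@@](O)(C(=O)OCc2ccccc2)C[C@H]1OC(=O)c1ccc(OCc2ccccc2)c(OC)c1
F8 | step 10 | 3-O-benzyl diester, 3-O-benzyl ether of 18 | COc1cc(C(=O)O[C@@H]2[C@H](OCc3ccccc3)C[C@@](O)(C(=O)OCc3ccccc3)C[C@H]2OC(=O)c2ccc(OCc3ccccc3)c(OC)c2)ccc1OCc1ccccc1
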